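**Retrosynthetic overview**
- Last disconnection: the pendant 4-methoxy-2-pyranone (ring C) is cut at its C5–C6 bond into a carbene-generated acyl anion of a cyclobutanecarbaldehyde and methyl (E)-4-bromo-3-methoxybut-2-enoate used as a γ-electrophile; enol lactonisation then closes ring C.
- Cyclobutane (ring B) and all four stereocentres: enantioselective [2+2] photocycloaddition of a chiral cinnamaldehyde eniminium ion across the 5,6-double bond of 4-methoxy-6-(2-phenylethyl)-2H-pyran-2-one, which turns the purchased pyranone (ring A) into the fused dihydropyranone.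
- The phenethylpyranone comes from benzylation of the methyl group of 4-methoxy-6-methyl-2H-pyran-2-one.
- Ring order: A (purchased), B (step 2), C (step 3).

Assumption: the (S)-configured pyrrolidine auxiliary of step 2 is taken to give the enantiomer drawn; if the facial sense proves opposite, its commercially available (R)-enantiomer is used with no other change.

**Step 1**
Reactants: 1 4-methoxy-6-methyl-2H-pyran-2-one; 2 benzyl bromide
Product: 4 4-methoxy-6-(2-phenylethyl)-2H-pyran-2-one, via lithium dienolate 3 (not isolated)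
Conditions: LiN(iPr)2 (1.1 equiv), THF, −78 °C, 30 min; then 2 (1.0 equiv), −78 to −30 °C
Reagents that add atoms: none
Why: Kinetic deprotonation of the vinylogous methyl group gives the extended dienolate 3, which is alkylated at the exocyclic carbon by benzyl bromide (vinylogous enolate alkylation); no stereocentre is formed.

**Step 2**
Reactants: 4 4-methoxy-6-(2-phenylethyl)-2H-pyran-2-one; 5 (E)-cinnamaldehyde; 6 (S)-2-(methoxydiphenylmethyl)pyrrolidine
Product: 9 (1R,6S,7S,8R)-5-methoxy-3-oxo-7-phenyl-1-(2-phenylethyl)-2-oxabicyclo[4.2.0]oct-4-ene-8-carbaldehyde, via eniminium salt 7 (not isolated), via cyclobutyl iminium salt 8 (not isolated)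
Conditions: 5 (1 equiv), 6 (1 equiv), HBF4·OEt2 (1 equiv), 4 Å MS, MeCN, rt, 2 h; then 4 (4 equiv, excess recovered), Ru(bpz)3(PF6)2 (2.5 mol %, bpz = 2,2'-bipyrazine), 458 nm LED, rt; then THF/H2O, rt, no base
Reagents that add atoms: water, O
Why: Triplet energy transfer from the ruthenium sensitizer to eniminium ion 7 starts a stepwise [2+2] photocycloaddition (chiral eniminium [2+2] photocycloaddition) across the diene-like 5,6-double bond of 4, in which the α-carbon bonds to C6 so that the radical left at C5 is delocalised over the enoate and closure at the benzylic carbon gives the cis-fused bicycle; the E-alkene gives phenyl trans to the iminium carbon, head-to-tail stacking of the phenyl ring over the pyranone places phenyl on the lactone face, the methoxydiphenylmethyl arm of the auxiliary shields one face of the eniminium to fix the absolute configuration of all four stereocentres, and base-free hydrolysis of 8 releases aldehyde 9 without β-elimination of the lactone oxygen.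

**Step 3**
Reactants: 9 (1R,6S,7S,8R)-5-methoxy-3-oxo-7-phenyl-1-(2-phenylethyl)-2-oxabicyclo[4.2.0]oct-4-ene-8-carbaldehyde; 10 methyl (2E)-4-bromo-3-methoxybut-2-enoate
Product: 13 (1R,6S,7S,8S)-5-methoxy-8-(4-methoxy-2-oxo-2H-pyran-6-yl)-7-phenyl-1-(2-phenylethyl)-2-oxabicyclo[4.2.0]oct-4-en-3-one, via Breslow enaminol 11 (not isolated), via keto ester 12 (not isolated)
Conditions: 10 (1.5 equiv), 3-(2,6-diisopropylphenyl)-5,6,7,8-tetrahydro-4H-cyclohepta[d]thiazol-3-ium perchlorate (20 mol %), K2CO3 (1.5 equiv), MeCN, rt; then 50 °C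
Reagents that add atoms: none
Why: Proposed new method: the thiazolylidene adds to aldehyde 9 to give Breslow enaminol 11, an acyl anion equivalent whose carbon attacks the primary allylic bromide of 10 (direct SN2, or single-electron transfer to 10 followed by recombination of the ketyl and allyl radicals, both giving the same bond), so that the aldehyde carbon and the bromomethyl carbon, both electrophilic in their native form, are joined and keto ester 12 is released together with the free carbene; 12 is a vinylogous β-keto ester whose (E)-geometry holds the ester beside the ketone enol, so carbonate-promoted enol O-acylation closes the aromatic 4-methoxy-2-pyranone with loss of methanol and no stereocentre is touched; the closest known reactions are the thiazolylidene/carbonate coupling of aldehydes with benzylic halides, radical carbene catalysis of aliphatic aldehydes with alkyl electrophiles, and the base-induced cyclisation of 5-oxo-3-methoxypent-2-enoates to 4-methoxy-2-pyranones.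

**Compound list**
1 | 4-methoxy-6-methyl-2H-pyran-2-one | Cc1cc(OC)cc(=O)o1 | starting material
2 | benzyl bromide | BrCc1ccccc1 | starting material
3 | lithium dienolate of 1, lithium (4-methoxy-2-oxo-2H-pyran-6-yl)methanide | [Li+].[CH2-]c1cc(OC)cc(=O)o1 | intermediate
4 | 4-methoxy-6-(2-phenylethyl)-2H-pyran-2-one | O=c1cc(OC)cc(CCc2ccccc2)o1 | intermediate
5 | (E)-cinnamaldehyde, (2E)-3-phenylprop-2-enal | O=C/C=C/c1ccccc1 | starting material
6 | (S)-2-(methoxydiphenylmethyl)pyrrolidine | COC(c1ccccc1)(c1ccccc1)[C@@H]1CCCN1 | starting material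
7 | eniminium salt: (2S)-2-(methoxydiphenylmethyl)-1-[(2E)-3-phenylprop-2-en-1-ylidene]pyrrolidinium tetrafluoroborate | c1ccccc1/C=C/C=[N+]1CCC[C@H]1C(OC)(c1ccccc1)c1ccccc1.F[B-](F)(F)F | intermediate
8 | cyclobutyl iminium salt: iminium tetrafluoroborate of aldehyde 9 with amine 6, ring stereocentres as in 9 | COC1=CC(=O)O[C@]2(CCc3ccccc3)[C@H]1[C@H](c1ccccc1)[C@H]2C=[N+]1CCC[C@H]1C(OC)(c1ccccc1)c1ccccc1.F[B-](F)(F)F | intermediate
9 | (1R,6S,7S,8R)-5-methoxy-3-oxo-7-phenyl-1-(2-phenylethyl)-2-oxabicyclo[4.2.0]oct-4-ene-8-carbaldehyde (phenyl cis to the ring-fusion C–C(OMe) bond, formyl cis to the phenethyl group) | COC1=CC(=O)O[C@]2(CCc3ccccc3)[C@H]1[C@H](c1ccccc1)[C@H]2C=O | intermediate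
10 | methyl (2E)-4-bromo-3-methoxybut-2-enoate | BrC/C(OC)=C\C(=O)OC | starting material
11 | Breslow enaminol: adduct of the thiazolylidene with the formyl carbon of 9, ring stereocentres as in 9 | COC1=CC(=O)O[C@]2(CCc3ccccc3)[C@H]1[C@H](c1ccccc1)[C@H]2C(O)=C1SC2=C(CCCCC2)N1c1c(C(C)C)cccc1C(C)C | intermediate
12 | keto ester: methyl (2E)-3-methoxy-5-[(1R,6S,7S,8R)-5-methoxy-3-oxo-7-phenyl-1-(2-phenylethyl)-2-oxabicyclo[4.2.0]oct-4-en-8-yl]-5-oxopent-2-enoate | COC1=CC(=O)O[C@]2(CCc3ccccc3)[C@H]1[C@H](c1ccccc1)[C@H]2C(=O)C/C(OC)=C\C(=O)OC | intermediate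
13 | (1R,6S,7S,8S)-5-methoxy-8-(4-methoxy-2-oxo-2H-pyran-6-yl)-7-phenyl-1-(2-phenylethyl)-2-oxabicyclo[4.2.0]oct-4-en-3-one | COC1=CC(=O)O[C@]2(CCc3ccccc3)[C@H]1[C@H](c1ccccc1)[C@H]2c1cc(OC)cc(=O)o1 | target

**Totals and risks**
Total step count: 3. Longest linear sequence: 3 (1 to 4 to 9 to 13).

Steps most likely to fail, in order of risk:

Step 2. The 5,6-double bond of a 2-pyranone has not been used as the olefin partner of an eniminium photocycloaddition, so regiochemistry, the phenyl-on-lactone-face diastereomer and the level of enantiocontrol are all unproven. Fallback, setting out from 1 and 4: condensation of 1 with benzaldehyde (Mg(OMe)2, MeOH, reflux) gives 4-methoxy-6-[(E)-2-phenylethenyl]-2H-pyran-2-one F1. Irradiating F1 with excess 4 in the presence of thioxanthen-9-one (405 nm, MeCN) gives the head-to-tail heterodimer as the racemate, that is 13 together with its mirror image F2. Preparative chiral SFC then delivers 13, where this fallback comes back to the route.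

Step 3. The carbene may be alkylated by the bromide, an α-branched aliphatic aldehyde forms the enaminol slowly, and aldehyde 9 is a β-acyloxy aldehyde that can lose the lactone oxygen by E1cB under base. Fallback, setting out from 9 and 10: zinc dust in THF converts 10 into its zinc dienolate, which adds through the γ-carbon to the aldehyde to give the hydroxy ester F3. F3 lactonises in the flask to the 5,6-dihydropyranone F4 (both carbinol epimers converge). Dehydrogenation with DDQ in dioxane at 80 °C gives 13, where this fallback comes back to the route.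

Step 1. Over-alkylation or competing ring metalation can lower the yield. Fallback, setting out from 2: commercial 4-hydroxy-6-methyl-2H-pyran-2-one is converted into its dianion (LiN(iPr)2, 2.2 equiv, THF, −78 °C) and benzylated at the methyl carbon by 2 to give 4-hydroxy-6-(2-phenylethyl)-2H-pyran-2-one F5. O-Methylation (Me2SO4, K2CO3, acetone, reflux) gives 4, where this fallback comes back to the route.

**Further compounds**
F1 | step 2 | 4-methoxy-6-[(E)-2-phenylethenyl]-2H-pyran-2-one (5,6-dehydrokawain) | O=c1cc(OC)cc(/C=C/c2ccccc2)o1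
F2 | step 2 | (1S,6R,7R,8R)-5-methoxy-8-(4-methoxy-2-oxo-2H-pyran-6-yl)-7-phenyl-1-(2-phenylethyl)-2-oxabicyclo[4.2.0]oct-4-en-3-one, the mirror image of 13 | COC1=CC(=O)O[C@@]2(CCc3ccccc3)[C@@H]1[C@@H](c1ccccc1)[C@@H]2c1cc(OC)cc(=O)o1
F3 | step 3 | methyl (2E)-5-hydroxy-3-methoxy-5-[5-methoxy-3-oxo-7-phenyl-1-(2-phenylethyl)-2-oxabicyclo[4.2.0]oct-4-en-8-yl]pent-2-enoate, ring stereocentres as in 9, both carbinol epimers | COC1=CC(=O)O[C@]2(CCc3ccccc3)[C@H]1[C@H](c1ccccc1)[C@H]2C(O)C/C(OC)=C\C(=O)OC
F4 | step 3 | 5-methoxy-8-(4-methoxy-6-oxo-3,6-dihydro-2H-pyran-2-yl)-7-phenyl-1-(2-phenylethyl)-2-oxabicyclo[4.2.0]oct-4-en-3-one, ring stereocentres as in 13, both epimers at the new ring carbon | COC1=CC(=O)O[C@]2(CCc3ccccc3)[C@H]1[C@H](c1ccccc1)[C@H]2C1CC(OC)=CC(=O)O1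
F5 | step 1 | 4-hydroxy-6-(2-phenylethyl)-2H-pyran-2-one | O=c1cc(O)cc(CCc2ccccc2)o1
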